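Everything rests on making the O–C4 and C4–C5 bonds together (germacrane numbering; labels are listed below). A copper carbenoid at C4, tethered through C3–C2 to C1 of an eight-membered furo-fused cyclic ether (O, C5, C6, C7, C8, C9, C10, C1), is trapped by the ring oxygen; the oxonium ylide then undergoes a Stevens [1,2]-shift of the furfuryl carbon C5 from oxygen to C4. One operation closes the tetrahydrofuranone, enlarges the eight-membered ether to the nine-membered ring O–C1–C10–C9–C8–C7–C6–C5–C4 and sets quaternary C4 from C1. The step exploits the furanone oxygen flanked by C1 and the α-keto quaternary C4; a furan masks the ylidene butenolide and stabilises the migrating carbon.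

Key step: step 13

Remark (labels and assumptions): furanone ring O–C1=C2–C3(=O)–C4(CH3); C5H=C6–O(lactone); C7=C11(C13H2OAc)–C12(=O); C8 carries the acyloxy group, C9 is CH2, C10 carries CH3. In the furan intermediates the furan is O–C6=C7–C11=C12 and the eight-membered ether is O–C5H2–C6=C7–C8–C9–C10–C1. TIPS = tri(propan-2-yl)silyl, TBS = tert-butyldimethylsilyl. The ligand antipodes in steps 5 and 7 are assigned by analogy and would be confirmed on the first batch.

Step 1
Reactants: 1 furan-3,4-diyldimethanol
Product: 2 [4-(TIPS-oxymethyl)furan-3-yl]methanol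
Conditions: NaH (1.0 equiv), THF, 0 °C; TIPSCl (1.0 equiv), rt
Reagents that add atoms: chlorotri(propan-2-yl)silane, CC(C)[Si](Cl)(C(C)C)C(C)C
Why: Monosilylation of the symmetrical diol through its monosodium alkoxide (silyl ether formation) should leave one hydroxymethyl group free.

Step 2
Reactants: 2 [4-(TIPS-oxymethyl)furan-3-yl]methanol
Product: 3 4-(TIPS-oxymethyl)furan-3-carbaldehyde
Conditions: MnO2 (excess), CH2Cl2, rt
Reagents that add atoms: none
Why: MnO2 oxidation of the furylic (benzylic-type) primary alcohol should stop at the aldehyde, which becomes C8.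

Step 3
Reactants: 3 4-(TIPS-oxymethyl)furan-3-carbaldehyde
Product: 5 2-(hydroxymethyl)-4-(TIPS-oxymethyl)furan-3-carbaldehyde, via lithium α-amino alkoxide 4 (not isolated)
Conditions: LiN(CH3)CH2CH2N(CH3)2 (from the amine and n-BuLi), THF, −78 °C; n-BuLi, −20 °C; (CH2O)n, −78 °C to rt; H2O
Reagents that add atoms: formaldehyde (as paraformaldehyde), C=O
Why: The in-situ α-amino alkoxide masks the formyl group and directs ortho-lithiation to the adjacent furan α-carbon C6, and the aryllithium adds to formaldehyde (directed ortho-metalation and hydroxymethylation), which installs C5.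

Step 4
Reactants: 5 2-(hydroxymethyl)-4-(TIPS-oxymethyl)furan-3-carbaldehyde
Product: 6 2-(bromomethyl)-4-(TIPS-oxymethyl)furan-3-carbaldehyde
Conditions: PPh3, NBS, CH2Cl2, −20 °C
Reagents that add atoms: N-bromosuccinimide, O=C1CCC(=O)N1Br
Why: Appel-type bromination through the alkoxyphosphonium salt should convert the primary alcohol without touching the aldehyde, and the 3-formyl group keeps the furfuryl bromide an SN2 electrophile.

Step 5
Reactants: 7 methacrolein
Product: 9 methyl (3S)-3-hydroxy-4-methylpent-4-enoate, via silyl aldol adduct 8 (not isolated)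
Conditions: Ti(OiPr)4 (5 mol%), chiral binaphthyl aminophenol Schiff-base ligand, 3,5-di-tert-butylsalicylic acid, Et2O, −10 °C; then 1 M HCl, THF
Reagents that add atoms: 1-methoxy-1-(trimethylsilyloxy)ethene, C=C(OC)O[Si](C)(C)C
Why: A catalytic enantioselective Mukaiyama aldol addition of the acetate silyl ketene acetal to the enal should set C1 by catalyst control (ligand antipode chosen for 3S), and the acidic work-up frees the alcohol.

Step 6
Reactants: 6 2-(bromomethyl)-4-(TIPS-oxymethyl)furan-3-carbaldehyde; 9 methyl (3S)-3-hydroxy-4-methylpent-4-enoate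
Product: 10 methyl (3S)-3-{[3-formyl-4-(TIPS-oxymethyl)furan-2-yl]methoxy}-4-methylpent-4-enoate
Conditions: Ag2O, 4 Å sieves, CH2Cl2, rt, dark
Reagents that add atoms: none
Why: A Ag2O-promoted Williamson etherification should join C5 to the C1 oxygen under neutral conditions that spare the β-hydroxy ester from retro-aldol cleavage.

Step 7
Reactants: 10 methyl (3S)-3-{[3-formyl-4-(TIPS-oxymethyl)furan-2-yl]methoxy}-4-methylpent-4-enoate
Product: 11 methyl (3S)-3-({3-[(1S)-1-hydroxyprop-2-en-1-yl]-4-(TIPS-oxymethyl)furan-2-yl}methoxy)-4-methylpent-4-enoate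
Conditions: (CH2=CH)2Zn, (−)-DAIB (10 mol%), toluene, −20 to 0 °C; H2O
Reagents that add atoms: divinylzinc, C=C[Zn]C=C
Why: An amino-alcohol-catalysed enantioselective vinylzinc addition to the aromatic aldehyde should set C8 by catalyst control (8S by analogy with the established sense of this ligand for aryl aldehydes), and the ester is inert to the organozinc.

Step 8
Reactants: 11 methyl (3S)-3-({3-[(1S)-1-hydroxyprop-2-en-1-yl]-4-(TIPS-oxymethyl)furan-2-yl}methoxy)-4-methylpent-4-enoate
Product: 12 furo-fused oxocine allylic alcohol (1S,8S)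
Conditions: second-generation Grubbs catalyst (10 mol%), 1,4-benzoquinone (20 mol%), CH2Cl2 (2 mM), 40 °C
Reagents that add atoms: none
Why: Ring-closing metathesis should form the eight-membered ether because the cis-disposed furan substituents act as an ortho-fused template, and the ring forces the trisubstituted C9=C10 olefin cis.

Step 9
Reactants: 12 furo-fused oxocine allylic alcohol (1S,8S)
Product: 13 furo-fused oxocane alcohol (1S,8S,10S)
Conditions: [Ir(cod)(PCy3)(py)]PF6 (5 mol%), H2 (1 atm), CH2Cl2, 0 °C to rt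
Reagents that add atoms: none
Why: Hydroxyl-directed homogeneous hydrogenation delivers hydrogen to the olefin face bound through the C8 hydroxyl, which is also the face opposite the C1 side chain, so the C10 methyl ends trans to C8–OH (10S), and the cationic iridium catalyst leaves the furan untouched.

Step 10
Reactants: 13 furo-fused oxocane alcohol (1S,8S,10S)
Product: 14 C8 O-TBS oxocane methyl ester
Conditions: TBSOTf, 2,6-lutidine, CH2Cl2, −78 °C
Reagents that add atoms: tert-butyldimethylsilyl trifluoromethanesulfonate, CC(C)(C)[Si](C)(C)OS(=O)(=O)C(F)(F)F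
Why: Silylation of the secondary alcohol (silyl triflate with a hindered base) masks C8–OH for the acyl activation and carbenoid steps.

Step 11
Reactants: 14 C8 O-TBS oxocane methyl ester
Product: 15 C8 O-TBS oxocane carboxylic acid
Conditions: LiOH, THF/MeOH/H2O, 0 °C to rt; 1 M HCl to pH 4
Reagents that add atoms: lithium hydroxide, [Li+].[OH-]
Why: Saponification of the methyl ester should free the C3 acid, and the β-alkoxy carboxylate does not eliminate under aqueous hydroxide.

Step 12
Reactants: 15 C8 O-TBS oxocane carboxylic acid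
Product: 17 α-methyl α-diazo ketone, via mixed carbonic anhydride 16 (not isolated)
Conditions: i-BuOCOCl, N-methylmorpholine, THF, −20 °C; CH3CHN2, Et2O, −20 to 0 °C
Reagents that add atoms: diazoethane, CC=[N+]=[N-]
Why: Acylation of diazoethane by the mixed anhydride (diazo ketone synthesis) should give the C3 ketone with the diazo carbon C4 already carrying its methyl group.

Step 13
Reactants: 17 α-methyl α-diazo ketone
Product: 19 bridged tetrahydrofuran-3-one (1S,4S,8S,10S), via bicyclic oxonium ylide 18 (not isolated)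
Conditions: Cu(hfacac)2 (copper bis(hexafluoroacetylacetonate), 5 mol%), CH2Cl2 (5 mM, slow addition), reflux
Reagents that add atoms: none
Why: The copper carbenoid formed from 17 is attacked by a lone pair of the ring ether oxygen (five-membered ring closure onto the carbenoid carbon C4) to give oxonium ylide 18, whose O–C5 bond cleaves to a caged furfuryl/α-oxo radical pair that recombines at C4 (Stevens [1,2]-shift). The closest known reaction type is the [1,2]-shift of cyclic oxonium ylides from benzylic ethers with Cu(hfacac)2 or Rh2(OAc)4, which gives oxygen-bridged medium rings by one-atom ring expansion. The tetrahydrofuran-3-one closes by heteroatom attack on the carbenoid, and the nine-membered oxa-ring, together with the ten-membered carbocycle, arises by 1,2-migration of C5 from oxygen to C4 out of the eight-membered ring. The new stereocentre C4 is controlled by C1: the C5–C10 tether can span the oxygen bridge on one face only, so C5 is delivered to the C4 face syn to C10 (1S gives 4S). The step needs ylide formation to outrun 1,2-hydride migration and C–H insertion of the methyl carbenoid (fast five-membered ylide closure with the electrophilic copper catalyst) and the [1,2]-shift to outrun [2,3]- or [1,4]-shifts (a [2,3]-shift would have to dearomatise the furan at its fully substituted C7).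

Step 14
Reactants: 19 bridged tetrahydrofuran-3-one (1S,4S,8S,10S)
Product: 21 bridged 3(2H)-furanone bis-silyl ether (4S,8S,10S), via trimethylsilyl enol ether 20 (not isolated)
Conditions: TMSOTf, Et3N, CH2Cl2, 0 °C; Pd(OAc)2 (1.1 equiv), MeCN, rt
Reagents that add atoms: none
Why: In this Saegusa–Ito oxidation only C2 can enolise (C4 is quaternary), and β-hydride elimination from the palladium enolate takes the C1 hydrogen to give the vinylogous ester, which removes the relay stereocentre C1.

Step 15
Reactants: 21 bridged 3(2H)-furanone bis-silyl ether (4S,8S,10S)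
Product: 22 furanone C8,C13-diol
Conditions: HF·pyridine, pyridine, THF, 0 °C to rt
Reagents that add atoms: none
Why: Fluoride-mediated desilylation should remove both silyl ethers while the buffered medium leaves the vinylogous ester and the furan intact.

Step 16
Reactants: 22 furanone C8,C13-diol
Product: 23 furanone C13 acetate C8 alcohol
Conditions: AcCl (1.05 equiv), 2,4,6-collidine, CH2Cl2, −78 °C
Reagents that add atoms: acetyl chloride, CC(Cl)=O
Why: Chemoselective acylation: the unhindered primary C13 alcohol should be acetylated much faster than the hindered secondary C8 alcohol at low temperature.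

Step 17
Reactants: 24 ethyl 2-(hydroxymethyl)acrylate
Product: 25 ethyl 2-(TBS-oxymethyl)acrylate
Conditions: TBSCl, imidazole, DMF, rt
Reagents that add atoms: tert-butylchlorodimethylsilane, CC(C)(C)[Si](C)(C)Cl
Why: Standard silyl protection of the primary allylic alcohol prevents self-esterification of the acid in step 19.

Step 18
Reactants: 25 ethyl 2-(TBS-oxymethyl)acrylate
Product: 26 2-(TBS-oxymethyl)acrylic acid
Conditions: LiOH, THF/H2O, 0 °C; 1 M HCl to pH 4
Reagents that add atoms: lithium hydroxide, [Li+].[OH-]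
Why: Saponification of the ethyl ester should give the acid, and the primary TBS ether survives cold hydroxide.

Step 19
Reactants: 23 furanone C13 acetate C8 alcohol; 26 2-(TBS-oxymethyl)acrylic acid
Product: 27 furan C8 ester (4S,8S,10S)
Conditions: DCC, DMAP (cat.), CH2Cl2, 0 °C to rt
Reagents that add atoms: none
Why: Steglich esterification acylates the C8 alcohol with retention, since the C8–O bond is not broken.

Step 20
Reactants: 27 furan C8 ester (4S,8S,10S)
Product: 31 O-TBS ylidene butenolide (4S,8S,10S), via furan endoperoxide 28 (not isolated), via γ-hydroxybutenolide 29 (not isolated), via hemiketal mesylate 30 (not isolated)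
Conditions: O2, hν (visible), methylene blue, i-Pr2NEt, CH2Cl2, −78 °C; then MsCl, Et3N, −78 to 0 °C
Reagents that add atoms: dioxygen, O=O
Why: [4+2] cycloaddition of singlet oxygen across C6/C12 of the furan, base-induced Kornblum–DeLaMare opening of the endoperoxide at its only C–H (C12) and dehydration through the mesylate should give the γ-ylidene butenolide, whose C5=C6 geometry is dictated by the nine-membered ring (C4 cis to C7), while the electron-poor acrylate and furanone olefins do not react with singlet oxygen.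

Step 21
Reactants: 31 O-TBS ylidene butenolide (4S,8S,10S)
Product: 32 CNP0193735.1
Conditions: HF·pyridine, pyridine, THF, 0 °C
Reagents that add atoms: none
Why: Fluoride cleavage of the primary silyl ether (desilylation) should free the hydroxymethyl group without touching the acetate, the esters or the enol lactone.

Compound list
1 | furan-3,4-diyldimethanol | OCc1cocc1CO | starting material
2 | [4-(TIPS-oxymethyl)furan-3-yl]methanol | OCc1cocc1CO[Si](C(C)C)(C(C)C)C(C)C | intermediate
3 | 4-(TIPS-oxymethyl)furan-3-carbaldehyde | O=Cc1cocc1CO[Si](C(C)C)(C(C)C)C(C)C | intermediate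
4 | lithium α-amino alkoxide from 3 and lithium N,N,N'-trimethylethylenediamide (formed in situ) | CN(C)CCN(C)C([O-])c1cocc1CO[Si](C(C)C)(C(C)C)C(C)C.[Li+] | intermediate
5 | 2-(hydroxymethyl)-4-(TIPS-oxymethyl)furan-3-carbaldehyde | O=Cc1c(CO)occ1CO[Si](C(C)C)(C(C)C)C(C)C | intermediate
6 | 2-(bromomethyl)-4-(TIPS-oxymethyl)furan-3-carbaldehyde | O=Cc1c(CBr)occ1CO[Si](C(C)C)(C(C)C)C(C)C | intermediate
7 | methacrolein (2-methylprop-2-enal) | C=C(C)C=O | starting material
8 | methyl (3S)-4-methyl-3-(trimethylsilyloxy)pent-4-enoate (formed in situ) | C=C(C)[C@@H](O[Si](C)(C)C)CC(=O)OC | intermediate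
9 | methyl (3S)-3-hydroxy-4-methylpent-4-enoate | C=C(C)[C@@H](O)CC(=O)OC | intermediate
10 | methyl (3S)-3-{[3-formyl-4-(TIPS-oxymethyl)furan-2-yl]methoxy}-4-methylpent-4-enoate | C=C(C)[C@@H](OCc1occ(CO[Si](C(C)C)(C(C)C)C(C)C)c1C=O)CC(=O)OC | intermediate
11 | methyl (3S)-3-({3-[(1S)-1-hydroxyprop-2-en-1-yl]-4-(TIPS-oxymethyl)furan-2-yl}methoxy)-4-methylpent-4-enoate | C=C(C)[C@@H](OCc1occ(CO[Si](C(C)C)(C(C)C)C(C)C)c1[C@@H](O)C=C)CC(=O)OC | intermediate
12 | furo-fused oxocine allylic alcohol: ring O–C5H2–C6=C7(furan)–C8H(OH)–C9H=C10(CH3)–C1H(CH2CO2CH3), cis C9=C10, C11–CH2OTIPS, (1S,8S) | O1Cc2occ(CO[Si](C(C)C)(C(C)C)C(C)C)c2[C@@H](O)/C=C(C)\[C@@H]1CC(=O)OC | intermediate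
13 | furo-fused oxocane alcohol: as 12 with C9H2–C10H(CH3), C10 methyl trans to C8–OH and cis to the C1 side chain, (1S,8S,10S) | O1Cc2occ(CO[Si](C(C)C)(C(C)C)C(C)C)c2[C@@H](O)C[C@H](C)[C@@H]1CC(=O)OC | intermediate
14 | C8 O-TBS ether of 13 (methyl ester) | O1Cc2occ(CO[Si](C(C)C)(C(C)C)C(C)C)c2[C@@H](O[Si](C)(C)C(C)(C)C)C[C@H](C)[C@@H]1CC(=O)OC | intermediate
15 | C8 O-TBS oxocane carboxylic acid (C1–CH2–CO2H) | O1Cc2occ(CO[Si](C(C)C)(C(C)C)C(C)C)c2[C@@H](O[Si](C)(C)C(C)(C)C)C[C@H](C)[C@@H]1CC(=O)O | intermediate
16 | mixed isobutyl carbonic anhydride of 15 (formed in situ) | O1Cc2occ(CO[Si](C(C)C)(C(C)C)C(C)C)c2[C@@H](O[Si](C)(C)C(C)(C)C)C[C@H](C)[C@@H]1CC(=O)OC(=O)OCC(C)C | intermediate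
17 | α-methyl α-diazo ketone: C1–C2H2–C3(=O)–C4(=N2)–CH3 on the oxocane, (1S,8S,10S) | O1Cc2occ(CO[Si](C(C)C)(C(C)C)C(C)C)c2[C@@H](O[Si](C)(C)C(C)(C)C)C[C@H](C)[C@@H]1CC(=O)C(C)=[N+]=[N-] | intermediate
18 | bicyclic oxonium ylide: ring oxygen bonded to C1, C5 and the carbanionic C4 (formed in situ) | [O+]14Cc2occ(CO[Si](C(C)C)(C(C)C)C(C)C)c2[C@@H](O[Si](C)(C)C(C)(C)C)C[C@H](C)[C@@H]1CC(=O)[C-]4C | intermediate
19 | bridged tetrahydrofuran-3-one: O–C1H–C2H2–C3(=O)–C4(CH3), C4 joined to C5H2 of the furan, C8–OTBS, C13–OTIPS, (1S,4S,8S,10S) | CC(C)(C)[Si](C)(C)O[C@H]1C[C@H](C)[C@@H]2CC(=O)[C@](C)(Cc3occ(CO[Si](C(C)C)(C(C)C)C(C)C)c13)O2 | intermediate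
20 | trimethylsilyl enol ether of 19 (C2=C3–OSiMe3; formed in situ) | CC(C)(C)[Si](C)(C)O[C@H]1C[C@H](C)[C@@H]2C=C(O[Si](C)(C)C)[C@](C)(Cc3occ(CO[Si](C(C)C)(C(C)C)C(C)C)c13)O2 | intermediate
21 | bridged 3(2H)-furanone (C1=C2), C8–OTBS, C13–OTIPS, (4S,8S,10S) | CC(C)(C)[Si](C)(C)O[C@H]1C[C@H](C)C2=CC(=O)[C@](C)(Cc3occ(CO[Si](C(C)C)(C(C)C)C(C)C)c13)O2 | intermediate
22 | furanone C8,C13-diol (4S,8S,10S) | O[C@H]1C[C@H](C)C2=CC(=O)[C@](C)(Cc3occ(CO)c13)O2 | intermediate
23 | furanone C13 acetate with free C8–OH (4S,8S,10S) | O[C@H]1C[C@H](C)C2=CC(=O)[C@](C)(Cc3occ(COC(C)=O)c13)O2 | intermediate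
24 | ethyl 2-(hydroxymethyl)acrylate | C=C(CO)C(=O)OCC | starting material
25 | ethyl 2-(TBS-oxymethyl)acrylate | C=C(CO[Si](C)(C)C(C)(C)C)C(=O)OCC | intermediate
26 | 2-(TBS-oxymethyl)acrylic acid | C=C(CO[Si](C)(C)C(C)(C)C)C(=O)O | intermediate
27 | furan C8 2-(TBS-oxymethyl)acrylate ester, C13 acetate (4S,8S,10S) | C=C(CO[Si](C)(C)C(C)(C)C)C(=O)O[C@H]1C[C@H](C)C2=CC(=O)[C@](C)(Cc3occ(COC(C)=O)c13)O2 | intermediate
28 | furan endoperoxide (O–O across C6 and C12; formed in situ) | C=C(CO[Si](C)(C)C(C)(C)C)C(=O)O[C@H]1C[C@H](C)C2=CC(=O)[C@](C)(CC34OOC(O3)C(COC(C)=O)=C14)O2 | intermediate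
29 | γ-hydroxybutenolide (C6–OH hemiketal, C12 lactone carbonyl; formed in situ) | C=C(CO[Si](C)(C)C(C)(C)C)C(=O)O[C@H]1C[C@H](C)C2=CC(=O)[C@](C)(CC3(O)OC(=O)C(COC(C)=O)=C13)O2 | intermediate
30 | C6 hemiketal mesylate of 29 (formed in situ) | C=C(CO[Si](C)(C)C(C)(C)C)C(=O)O[C@H]1C[C@H](C)C2=CC(=O)[C@](C)(CC3(OS(C)(=O)=O)OC(=O)C(COC(C)=O)=C13)O2 | intermediate
31 | O-TBS ether of the target (C5=C6 ylidene butenolide) | C=C(CO[Si](C)(C)C(C)(C)C)C(=O)O[C@H]1C[C@H](C)C2=CC(=O)[C@](C)(/C=C3/OC(=O)C(COC(C)=O)=C31)O2 | intermediate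
32 | CNP0193735.1 | C=C(CO)C(=O)O[C@H]1C[C@H](C)C2=CC(=O)[C@](C)(/C=C3/OC(=O)C(COC(C)=O)=C31)O2 | target

Total step count: 21. Longest linear sequence: 18 steps (steps 1–4, 6–16 and 19–21).

Steps most likely to fail

Step 13. The methyl-bearing carbenoid may be lost to 1,2-hydride migration (giving the enone), to C–H insertion at C10–H or to a [1,4]-shift before the [1,2]-shift takes place. The fallback carries no methyl group on the carbenoid and brings it in later by alkylation; it sets out from 15 and comes back at 21. Acid 15 is activated as in step 12 (through 16) and treated with CH2N2 to give the diazomethyl ketone F1. Cu(hfacac)2 under the conditions of step 13 should give, through the oxonium ylide F2, the bridged ketone lacking the C4 methyl group F3. IBX (DMSO, 65 °C) should dehydrogenate F3 to the 2H-furanone F4. Deprotonation at C4 with LiN(SiMe3)2 and alkylation with CH3I (THF/DMPU, −78 °C) should then give 21, because the electrophile can approach C4 only from the face away from the C5–C10 bridge.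

Step 7. The facial selectivity of the vinyl transfer may be poor, because the ether oxygens flanking the formyl group can bind zinc and open an uncatalysed path. The fallback replaces catalyst control by separation and inversion; it sets out from 10 and comes back at 12. CH2=CHMgBr (THF, −78 °C) should give 11 together with its 8R epimer F5. Ring-closing metathesis of the mixture as in step 8 should give 12 and the 8R ring alcohol F6, which are ring diastereomers and should separate on silica. Mitsunobu inversion of F6 (4-nitrobenzoic acid, PPh3, DIAD) should give the 8S 4-nitrobenzoate F7, and K2CO3 in MeOH should return 12.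

Step 20. Material may be lost when the endoperoxide fragments by other channels or when other sites are photooxidised at this late stage. The fallback opens the furan by a polar oxidation instead; it sets out from 27 and comes back at 29, and from there at 31. NBS with NaHCO3 in aqueous acetone at −20 °C should open the furan to the (Z)-keto-enal F8 (C6 ketone, C12 aldehyde). Pinnick oxidation (NaClO2, NaH2PO4, 2-methylbut-2-ene, t-BuOH/H2O) should give the acid as its ring tautomer 29, and MsCl/Et3N as in step 20 should give 31 through 30.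

Further compounds
F1 | step 13 | diazomethyl ketone (C1–CH2–C(=O)–CH=N2) on the C8 O-TBS oxocane | O1Cc2occ(CO[Si](C(C)C)(C(C)C)C(C)C)c2[C@@H](O[Si](C)(C)C(C)(C)C)C[C@H](C)[C@@H]1CC(=O)C=[N+]=[N-]
F2 | step 13 | bicyclic oxonium ylide lacking the C4 methyl group | [O+]14Cc2occ(CO[Si](C(C)C)(C(C)C)C(C)C)c2[C@@H](O[Si](C)(C)C(C)(C)C)C[C@H](C)[C@@H]1CC(=O)[CH-]4
F3 | step 13 | bridged tetrahydrofuran-3-one lacking the C4 methyl group | CC(C)(C)[Si](C)(C)O[C@H]1C[C@H](C)[C@@H]2CC(=O)[C@H](Cc3occ(CO[Si](C(C)C)(C(C)C)C(C)C)c13)O2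
F4 | step 13 | bridged 2H-furanone lacking the C4 methyl group | CC(C)(C)[Si](C)(C)O[C@H]1C[C@H](C)C2=CC(=O)[C@H](Cc3occ(CO[Si](C(C)C)(C(C)C)C(C)C)c13)O2
F5 | step 7 | 8R epimer of 11 | C=C(C)[C@@H](OCc1occ(CO[Si](C(C)C)(C(C)C)C(C)C)c1[C@H](O)C=C)CC(=O)OC
F6 | step 7 | 8R epimer of 12 | O1Cc2occ(CO[Si](C(C)C)(C(C)C)C(C)C)c2[C@H](O)/C=C(C)\[C@@H]1CC(=O)OC
F7 | step 7 | 8S 4-nitrobenzoate of 12 | O1Cc2occ(CO[Si](C(C)C)(C(C)C)C(C)C)c2[C@@H](OC(=O)c3ccc(cc3)[N+](=O)[O-])/C=C(C)\[C@@H]1CC(=O)OC
F8 | step 20 | (Z)-keto-enal from oxidative opening of the furan in 27 | C=C(CO[Si](C)(C)C(C)(C)C)C(=O)O[C@H]1C[C@H](C)C2=CC(=O)[C@](C)(CC(=O)/C1=C(\C=O)COC(C)=O)O2
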